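**Plan**

- Retrosynthesis: the C6–C7 bond of the hexacosanoyl chain (ester carbonyl = C1) is cut homolytically into two primary alkyl radicals. Each is traced back to a carboxylic acid with one more carbon: henicosanoic acid and the pimelic half-ester HO2C(CH2)5CO2CH2CH2Ph. The ester C–O bond of the half-ester is then cut back to mono-tert-butyl pimelate and 2-phenylethanol.
- Forward: esterification, acidolysis of the tert-butyl ester, then a mixed Kolbe electrolysis joins the C20 and C6 pieces in the last step. This is a union of two carbons of like polarity by anodic radical coupling; no ring is formed.
- Enabling feature: C6 and C7 are unsubstituted CH2 groups inside the unbranched saturated methylene chain C2–C25, with no heteroatom, branch or π-system next to either, so both behave as simple primary radicals. The ester group (C1 and its oxygens) and the only ring, the phenyl of the 2-phenylethyl group, lie five and nine bonds from the coupling site.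
- Stereochemistry: the target has no stereocentre and no double-bond geometry, so nothing has to be set.

Key step: step 3

Assumption: mono-tert-butyl pimelate and henicosanoic acid are taken as catalogue compounds.

**Step 1**
Reactants: 1 7-tert-butoxy-7-oxoheptanoic acid (mono-tert-butyl pimelate); 2 2-phenylethanol
Product: 4 tert-butyl 2-phenylethyl heptanedioate, via O-acylisourea 3 (not isolated)
Conditions: DCC (1.1 equiv), DMAP (10 mol %), CH2Cl2, 0 °C to rt; urea filtered off
Reagents that add atoms: none
Why: Steglich esterification, in which DCC activates the free carboxyl group of 1 as the O-acylisourea 3 and DMAP relays the acyl group to the primary alcohol 2, while the tert-butyl ester is inert to these neutral conditions.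

**Step 2**
Reactants: 4 tert-butyl 2-phenylethyl heptanedioate
Product: 5 7-oxo-7-(2-phenylethoxy)heptanoic acid (mono-2-phenylethyl pimelate)
Conditions: TFA/CH2Cl2 1:3, 0 °C to rt; evaporation, toluene azeotrope, then NaHCO3 extraction and re-acidification to remove all TFA
Reagents that add atoms: none
Why: Acidolysis of a tert-butyl ester (alkyl–oxygen cleavage through the tert-butyl cation, lost as isobutene) is selective because the primary 2-phenylethyl ester cannot ionise in this way and is stable to anhydrous TFA at room temperature.

**Step 3**
Reactants: 5 7-oxo-7-(2-phenylethoxy)heptanoic acid (3.5 equiv); 6 henicosanoic acid (1 equiv)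
Product: 9 2-phenylethyl hexacosanoate, via icosyl radical 7 (not isolated), via 6-oxo-6-(2-phenylethoxy)hexyl radical 8 (not isolated)
Conditions: Pt anode/Pt cathode, undivided cell, constant current (ca. 0.3 A cm−2), NaOMe (5 mol % of total acid), MeOH–hexane 4:1, 45–50 °C; stopped while the electrolyte is still faintly acidic
Reagents that add atoms: none
Why: Mixed Kolbe electrolysis: the carboxylates of 5 and 6 are oxidised at the platinum anode to acyloxy radicals, which lose CO2 at once to give the primary alkyl radicals 8 and 7, and these combine in the dense radical layer at the electrode to form the C6–C7 bond of the hexacosanoyl chain, while the acid protons are reduced to H2 at the cathode. The closest known reaction type is the crossed Kolbe coupling of a fatty acid with a dicarboxylic acid half-ester, the classical anodic chain extension of long-chain acids, and it unites two carbons of like polarity, since both arrive as carboxyl-bearing carbons. No ring is closed and no stereocentre is formed. The selectivity needed is cross- over homo-coupling, which is purely statistical and is secured by running the readily made half-ester 5 in 3.5-fold excess, so that radical 7 should meet mainly 8; the symmetric by-products (a more polar C12 diester and nonpolar tetracontane) differ enough in polarity from 9 to be removed on silica. The second selectivity, radical coupling rather than further oxidation to a cation, is secured by the substrate, because both radical carbons are unsubstituted primary CH2 groups without α-heteroatom, α-branch or β-unsaturation, and by smooth Pt, high current density and a weakly acidic medium. The ester carbonyl lies five bonds and the phenyl ring nine bonds from the radical centre of 8, so neither is expected to interfere, and the low methoxide level of the 5 % neutralised electrolyte should leave the 2-phenylethyl ester unexchanged.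

**Compound list**

1 | 7-tert-butoxy-7-oxoheptanoic acid (mono-tert-butyl pimelate) | CC(C)(C)OC(=O)CCCCCC(=O)O | starting material
2 | 2-phenylethanol | OCCc1ccccc1 | starting material
3 | O-acylisourea of 1 with DCC, tert-butyl 7-[(N,N'-dicyclohexylcarbamimidoyl)oxy]-7-oxoheptanoate | CC(C)(C)OC(=O)CCCCCC(=O)OC(=NC1CCCCC1)NC1CCCCC1 | intermediate
4 | tert-butyl 2-phenylethyl heptanedioate | CC(C)(C)OC(=O)CCCCCC(=O)OCCc1ccccc1 | intermediate
5 | 7-oxo-7-(2-phenylethoxy)heptanoic acid (mono-2-phenylethyl pimelate) | OC(=O)CCCCCC(=O)OCCc1ccccc1 | intermediate
6 | henicosanoic acid | CCCCCCCCCCCCCCCCCCCCC(=O)O | starting material
7 | icosyl radical | [CH2]CCCCCCCCCCCCCCCCCCC | intermediate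
8 | 6-oxo-6-(2-phenylethoxy)hexyl radical | [CH2]CCCCC(=O)OCCc1ccccc1 | intermediate
9 | 2-phenylethyl hexacosanoate | CCCCCCCCCCCCCCCCCCCCCCCCCC(=O)OCCc1ccccc1 | target

Compounds 3, 7 and 8 form in the flask and are not isolated.

**Total step count:** 3
**Longest linear sequence:** 3 steps (1 → 4 → 5 → 9); henicosanoic acid 6 enters in the last step.

**Steps most likely to fail**

1. Step 3. The radicals may be consumed mainly by statistical homo-coupling. Waxy long-chain material may precipitate on the anode and passivate it, pushing the oxidation towards two-electron (cation) products. The 2-phenylethyl ester may undergo methanolysis if the electrolyte turns basic near the end. Fallback by polar, copper-catalysed chemistry, setting out from 2 and coming back at 9: 2 is esterified with purchased 6-bromohexanoic acid (OC(=O)CCCCCBr; cat. TsOH, toluene, Dean–Stark) to give 2-phenylethyl 6-bromohexanoate F1. Purchased 1-bromoicosane (CCCCCCCCCCCCCCCCCCCCBr) is converted with Mg in THF into icosylmagnesium bromide F2. F2 is then added slowly to F1 with Li2CuCl4 (2–3 mol %) in THF/NMP at −10 to 0 °C. This sp3–sp3 Grignard/alkyl bromide cross-coupling forms the same C6–C7 bond; substitution at the primary bromide should outpace addition to the ester at this temperature, giving 9.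

2. Step 1. The O-acylisourea may rearrange by O-to-N acyl shift to an unreactive N-acylurea faster than it is intercepted, and the urea may be hard to remove completely. Fallback by O-alkylation of the carboxylate instead of acyl activation, setting out from 1 and coming back at 4: 1 is treated with Cs2CO3 (0.5–0.6 equiv) in DMF to give caesium 7-tert-butoxy-7-oxoheptanoate F3. F3 is alkylated with purchased (2-bromoethyl)benzene (BrCCc1ccccc1) at rt to 40 °C in an SN2 reaction to give 4.

3. Step 2. The acidolysis may stall, the tert-butyl cation may be captured by the phenyl ring, and residual trifluoroacetate carried forward would itself be oxidised at the anode in step 3. Fallback that drops the protecting group altogether, setting out from 2 and coming back at 5: 2 is heated with a 3–4-fold excess of purchased pimelic acid (OC(=O)CCCCCC(=O)O) and cat. TsOH in toluene (Dean–Stark, Fischer esterification), so that statistics favour the mono-ester. The excess diacid is washed out with hot water, and 5 is separated from the neutral diester by extraction into aqueous NaHCO3 and re-acidification. New compounds on the way: none F0.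

**Further compounds**

F1 | step 3 | 2-phenylethyl 6-bromohexanoate | BrCCCCCC(=O)OCCc1ccccc1
F2 | step 3 | icosylmagnesium bromide | CCCCCCCCCCCCCCCCCCCC[Mg]Br
F3 | step 1 | caesium 7-tert-butoxy-7-oxoheptanoate | CC(C)(C)OC(=O)CCCCCC(=O)[O-].[Cs+]
F0 | step 2 | none | none
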